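Atom labels C1–C20 follow cembrane numbering of the target: C1 carries the acrylic acid, C3 the OH, C4–O–C7 is the THF, C8=C19, C11 the OAc, C12 the OH. The target is (1R,3R,4R,7S,11S,12R).
Assumption: a telescoped one-pot operation with no isolation counts as one step.

## Retrosynthetic overview
1. The acid comes from late oxidation of the C16 allylic alcohol. One electrochemical Ni step forms C7–C8 from a seco acetal/2-bromoalkene: the THF (C4–O–C7) closes first in situ, then the 14-membered carbocycle.
2. The seco chain comes from C12–C13 acylation (alkyllithium plus Weinreb amide). Chelate-controlled MeMgBr addition then sets C12, followed by acetylation at C11.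
3. The C1–C7/C13–C18 half comes from (R)-carvone. C1 is bought, C3 is set by Luche reduction, the ring C=C is cleaved, and C4 is set by Cram-chelate Grignard addition.
4. The C8–C12 half comes from L-malic acid. C11 is bought, and C9–C10 is formed by photoredox decarboxylative 2-bromoallylation.

## Route

**Step 1**
Reactants: 1, (R)-(−)-carvone
Product: 2, (5R)-5-(3-hydroxyprop-1-en-2-yl)-2-methylcyclohex-2-en-1-one (10-hydroxycarvone)
Conditions: SeO2 (0.5 equiv), t-BuOOH (3 equiv), CH2Cl2, rt. Any 10-al is carried on and converges in step 2.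
Reagents that add atoms: selenium dioxide O=[Se]=O; tert-butyl hydroperoxide CC(C)(C)OO (O source)
Why: SeO2 allylic hydroxylation (ene/[2,3]) attacks only the electron-rich isopropenyl CH3 because the enone C=C is deactivated, and the purchased C1 centre is untouched.

**Step 2**
Reactants: 2
Product: 3, (1R,5R)-5-(3-hydroxyprop-1-en-2-yl)-2-methylcyclohex-2-en-1-ol (cis-carveol type diol)
Conditions: NaBH4, CeCl3·7H2O, MeOH, −20 °C
Reagents that add atoms: none
Why: Luche 1,2-reduction delivers hydride axially to give the equatorial alcohol cis to the C1 side chain (≥95:5), which sets C3 (R) from C1.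

**Step 3**
Reactants: 3
Product: 4, bis-TES ether of 3
Conditions: TESCl (2.5 equiv), imidazole, CH2Cl2, 0 °C
Reagents that add atoms: chlorotriethylsilane CC[Si](Cl)(CC)CC
Why: This is a standard silylation, and TES is small enough to still chelate Mg in step 6.

**Step 4**
Reactants: 4
Product: 5, (3R,5R)-7-hydroxy-3-(triethylsilyloxy)-5-[3-(triethylsilyloxy)prop-1-en-2-yl]heptan-2-one
Conditions: O3 (1.0 equiv, Sudan Red 7B end point), CH2Cl2, −78 °C; PPh3; then NaBH(OAc)3, AcOH, rt (one pot)
Reagents that add atoms: ozone [O-][O+]=O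
Why: Both alkenes carry the same allylic OSi deactivation, so ozonolysis takes the trisubstituted ring alkene over the 1,1-disubstituted one (limonene-type selectivity), and NaBH(OAc)3 then reduces only the C13 aldehyde and leaves the C4 methyl ketone.

**Step 5**
Reactants: 5
Product: 6, (3R,5S)-7-iodo-3-(triethylsilyloxy)-5-[3-(triethylsilyloxy)prop-1-en-2-yl]heptan-2-one
Conditions: I2, PPh3, imidazole, CH2Cl2, 0 °C
Reagents that add atoms: iodine II
Why: Appel iodination of the only free (primary) alcohol proceeds under buffered conditions that spare TES ethers and the ketone.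

**Step 6**
Reactants: 6; 7, [2-(1,3-dioxan-2-yl)ethyl]magnesium bromide (commercial 0.5 M THF solution)
Product: 8, (3R,4R,6S)-1-(1,3-dioxan-2-yl)-8-iodo-3-methyl-4-(triethylsilyloxy)-6-[3-(triethylsilyloxy)prop-1-en-2-yl]octan-3-ol
Conditions: 7 (1.8 equiv), THF, −78 °C
Reagents that add atoms: 7, Br[Mg]CCC1OCCCO1
Why: In this Cram-chelate Grignard addition Mg bridges C4=O and C3–OTES and C5 attacks from the H-side of C3, which gives (4R) with C4–O syn to C3–O; the primary iodide is inert at −78 °C.

**Step 7**
Reactants: 9, L-(S)-malic acid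
Product: 10, 2-[(4S)-2,2-dimethyl-5-oxo-1,3-dioxolan-4-yl]acetic acid
Conditions: 2,2-dimethoxypropane, p-TsOH (cat.), rt
Reagents that add atoms: 2,2-dimethoxypropane COC(C)(C)OC
Why: Selective dioxolanone formation ties up the α-hydroxy acid and leaves the β-CO2H free, and C11 (S) is bought.

**Step 8**
Reactants: 11, 2,3-dibromopropene; 12, sodium benzenesulfinate
Product: 13, 2-bromoallyl phenyl sulfone
Conditions: DMF, rt
Reagents that add atoms: 11 C=C(Br)CBr; 12 [Na+].[O-]S(=O)c1ccccc1
Why: SN2 S-alkylation of sulfinate occurs at the allylic bromide.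

**Step 9**
Reactants: 10; 14, N-hydroxyphthalimide
Product: 15, NHPI (redox-active) ester of 10
Conditions: DIC, DMAP (cat.), CH2Cl2, rt
Reagents that add atoms: 14 ON1C(=O)c2ccccc2C1=O
Why: This is a Steglich-type esterification of the only free acid.

**Step 10**
Reactants: 15; 13 (2.5 equiv)
Product: 16, (5S)-5-(3-bromobut-3-en-1-yl)-2,2-dimethyl-1,3-dioxolan-4-one
Conditions: Ru(bpy)3(PF6)2 (1 mol %), Hantzsch ester (1.5 equiv), i-Pr2NEt, CH2Cl2, 450 nm LEDs, rt
Reagents that add atoms: 13 C=C(Br)CS(=O)(=O)c1ccccc1
Why: In this photoredox decarboxylative radical allylation (SH2′), the C10 radical adds to the CH2= terminus and expels PhSO2•, which forms C9–C10 and delivers the C8(Br)=C19H2 unit; the radical is not at C11.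

**Step 11**
Reactants: 16; 17, N,O-dimethylhydroxylamine hydrochloride
Product: 18, (2S)-5-bromo-2-hydroxy-N-methoxy-N-methylhex-5-enamide
Conditions: AlMe3, CH2Cl2, 0 °C → rt
Reagents that add atoms: 17 CNOC.Cl
Why: Weinreb aminolysis of the activated dioxolanone releases acetone and frees C11–OH for later chelation.

**Step 12**
Reactants: 8; 18 (1.4 equiv)
Product: 19, (5S,9R,11R,12R)-2-bromo-14-(1,3-dioxan-2-yl)-5,12-dihydroxy-12-methyl-11-(triethylsilyloxy)-9-[3-(triethylsilyloxy)prop-1-en-2-yl]tetradec-1-en-6-one
Conditions: 8: MeLi (1.0 equiv), then t-BuLi (2.1 equiv), Et2O/pentane, −78 °C; add 18 pre-treated with i-PrMgCl (1.05 equiv, THF, −78 °C); −78 → −40 °C; aq NH4Cl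
Reagents that add atoms: none beyond reactants 8 and 18
Why: In this Weinreb ketone synthesis the C4–OH is deprotonated first, I/Li exchange gives the C13 alkyllithium, and the chelated tetrahedral adduct stops over-addition; the α-alkoxide suppresses enolisation at C11.

**Step 13**
Reactants: 19
Product: 20, (5S,6R,9R,11R,12R)-2-bromo-14-(1,3-dioxan-2-yl)-6,12-dimethyl-11-(triethylsilyloxy)-9-[3-(triethylsilyloxy)prop-1-en-2-yl]tetradec-1-ene-5,6,12-triol
Conditions: MeMgBr (6 equiv), THF, −78 °C
Reagents that add atoms: methylmagnesium bromide C[Mg]Br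
Why: In the Cram cyclic (magnesium alkoxide chelate) model, methyl attacks the C12 ketone from the H-side of C11, which gives (12R) with C12–OH anti to C11–O in the C10–C13 zigzag.

**Step 14**
Reactants: 20
Product: 21, 5-O-acetate of 20 (C11–OAc)
Conditions: Ac2O (1.5 equiv), pyridine, DMAP (5 mol %), CH2Cl2, 0 °C
Reagents that add atoms: acetic anhydride CC(=O)OC(C)=O
Why: The only unprotected secondary alcohol is acylated, because the two tertiary alcohols do not react under these conditions.

**Step 15**
Reactants: 21
Product: 22, (1R,3R,4R,7S,11S,12R)-11-acetoxy-4,7-epoxycembra-8(19),15(17)-diene-3,12,16-triol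
Conditions: TMSCl (6 equiv), Zn(OTf)2 (10 mol %), 2,6-lutidine (2 equiv), NiBr2·dme (30 mol %), dtbbpy (33 mol %), n-Bu4NBr, THF/DMA 4:1, undivided cell, Zn(+)|RVC(−), 1.5 mA, 21 added over 12 h (final 1 mM), rt; then MeOH, 0 °C (HCl formed in situ removes TMS/TES)
Reagents that add atoms: none
Why: Proposed new method: Ni-electrocatalytic acetal/alkenyl-bromide reductive macrocyclisation, in which TMSCl/Zn(II) ionises the dioxane acetal so that C4–OH closes the THF and leaves a 2-chloro-THF, cathodic Ni(0) inserts into C8–Br, the alkenyl–Ni(II) is reduced to alkenyl–Ni(I), this abstracts Cl from C7 of the same chain and recombines with the α-oxy radical, and reductive elimination from Ni(III) forms C7–C8 and the 14-ring; halogen abstraction and rebound happen at one Ni centre, so high dilution should favour ring closure over oligomers, and C7 (S) is expected because the alkenyl–Ni arm is anchored through C3 on one face of C4, which makes the cis-2,5 (out,out-bicyclo[10.2.1]) closure the lower-strain one; the closest known reaction types are Ni-catalysed reductive cross-electrophile coupling of acetals (via α-chloro ethers) or glycosyl halides with aryl/alkenyl halides, and electrochemical Ni C(sp2)–C(sp3) cross-electrophile coupling, neither shown for aliphatic cyclic acetals or macrocyclisation.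

**Step 16**
Reactants: 22
Product: 23, the target
Conditions: TEMPO (0.2 equiv), PhI(OAc)2 (1.2 equiv), CH2Cl2, rt; then t-BuOH/H2O, 2-methyl-2-butene, NaH2PO4, NaClO2 (one pot)
Reagents that add atoms: sodium chlorite [Na+].[O-]Cl=O
Why: Oxoammonium oxidation takes the primary allylic alcohol over the hindered, neopentyl-like C3–OH, and Pinnick oxidation with a chlorine scavenger converts the enal to the acrylic acid without touching the acetate, the alkenes or any stereocentre.

## Compound list
1 | (R)-(−)-carvone | CC1=CC[C@H](CC1=O)C(C)=C | starting material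
2 | (R)-10-hydroxycarvone | CC1=CC[C@H](CC1=O)C(=C)CO | intermediate
3 | (1R,5R)-5-(3-hydroxyprop-1-en-2-yl)-2-methylcyclohex-2-en-1-ol | CC1=CC[C@H](C[C@H]1O)C(=C)CO | intermediate
4 | bis-TES ether of 3 | CC1=CC[C@H](C[C@H]1O[Si](CC)(CC)CC)C(=C)CO[Si](CC)(CC)CC | intermediate
5 | (3R,5R)-7-hydroxy keto bis-silyl ether | CC(=O)[C@H](O[Si](CC)(CC)CC)C[C@@H](CCO)C(=C)CO[Si](CC)(CC)CC | intermediate
6 | (3R,5S)-7-iodo ketone | CC(=O)[C@H](O[Si](CC)(CC)CC)C[C@@H](CCI)C(=C)CO[Si](CC)(CC)CC | intermediate
7 | [2-(1,3-dioxan-2-yl)ethyl]magnesium bromide | Br[Mg]CCC1OCCCO1 | starting material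
8 | (3R,4R,6S) tertiary alcohol iodide (C1–C7, C13–C18) | O1CCCOC1CC[C@@](C)(O)[C@H](O[Si](CC)(CC)CC)C[C@@H](CCI)C(=C)CO[Si](CC)(CC)CC | intermediate
9 | L-malic acid | OC(=O)C[C@H](O)C(=O)O | starting material
10 | (S)-malic acid acetonide acid | CC1(C)OC(=O)[C@H](CC(=O)O)O1 | intermediate
11 | 2,3-dibromopropene | C=C(Br)CBr | starting material
12 | sodium benzenesulfinate | [Na+].[O-]S(=O)c1ccccc1 | starting material
13 | 2-bromoallyl phenyl sulfone | C=C(Br)CS(=O)(=O)c1ccccc1 | intermediate
14 | N-hydroxyphthalimide | ON1C(=O)c2ccccc2C1=O | starting material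
15 | NHPI ester of 10 | CC1(C)OC(=O)[C@H](CC(=O)ON2C(=O)c3ccccc3C2=O)O1 | intermediate
16 | (5S)-5-(3-bromobut-3-en-1-yl)-2,2-dimethyl-1,3-dioxolan-4-one | CC1(C)OC(=O)[C@H](CCC(Br)=C)O1 | intermediate
17 | N,O-dimethylhydroxylamine hydrochloride | CNOC.Cl | starting material
18 | (2S)-5-bromo-2-hydroxy-N-methoxy-N-methylhex-5-enamide | CON(C)C(=O)[C@@H](O)CCC(Br)=C | intermediate
19 | seco α-hydroxy ketone (1R,3R,4R,11S) | O1CCCOC1CC[C@@](C)(O)[C@H](O[Si](CC)(CC)CC)C[C@@H](CCC(=O)[C@@H](O)CCC(Br)=C)C(=C)CO[Si](CC)(CC)CC | intermediate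
20 | seco triol (1R,3R,4R,11S,12R) | O1CCCOC1CC[C@@](C)(O)[C@H](O[Si](CC)(CC)CC)C[C@@H](CC[C@@](C)(O)[C@@H](O)CCC(Br)=C)C(=C)CO[Si](CC)(CC)CC | intermediate
21 | seco C11 acetate | O1CCCOC1CC[C@@](C)(O)[C@H](O[Si](CC)(CC)CC)C[C@@H](CC[C@@](C)(O)[C@@H](OC(C)=O)CCC(Br)=C)C(=C)CO[Si](CC)(CC)CC | intermediate
22 | 16-hydroxy macrocycle | C=C(CO)[C@@H]1CC[C@@](C)(O)[C@@H](OC(C)=O)CCC(=C)[C@@H]2CC[C@@](C)(O2)[C@H](O)C1 | intermediate
23 | target | C=C(C(=O)O)[C@@H]1CC[C@@](C)(O)[C@@H](OC(C)=O)CCC(=C)[C@@H]2CC[C@@](C)(O2)[C@H](O)C1 | target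

## Counts
Total steps: 16.
Longest linear sequence: 11 (steps 1–6, then 12–16).

## Steps most likely to fail
1. **Step 15 (proposed new step).**
   - Risks are reduction of the 2-chloro-THF to C7–H, protodebromination, oligomers, or the trans-C7 epimer. Trans-2,5-bridged THF macrocycles of this size do exist, so the cis preference is an expectation and not a guarantee.
   - The fallback uses known chemistry. Aqueous AcOH unmasks the C7 lactol and removes TES, and a classical stoichiometric CrCl2/NiCl2 Nozaki–Hiyama–Kishi macrocyclisation follows.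
   - MnO2 then oxidises C7–OH to the enone and C16–OH to the enal together, and Pinnick oxidation gives the acid.
   - Finally, Et3SiH/TMSOTf reduces the transannular C4–O–C7 hemiketal. Hydride arrives from the open, methyl-bearing face, which gives the cis-THF.
2. **Step 4 (alkene-selective ozonolysis).**
   - The fallback replaces rate-based selection with hydroxyl direction.
   - The order becomes Luche reduction of carvone first, then VO(acac)2/t-BuOOH epoxidation of cis-carveol, which reaches only the ring alkene.
   - SeO2 then acts on the single remaining alkene, followed by bis-silylation, H5IO6 cleavage of the epoxide, and NaBH(OAc)3.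
3. **Step 12 (alkyllithium/Weinreb union on a polyfunctional iodide).**
   - The fallback avoids organolithiums.
   - A CrCl2/cat. Co (vitamin B12) alkyl-chromium addition of iodide 8 is made to the O-TES α-oxy aldehyde derived from 16. The vinyl bromide is inert without Ni.
   - Dess–Martin oxidation then gives the same C12 ketone skeleton as its C11–OTES ether. TES can still chelate in step 13, but it must be removed before the acetylation in step 14.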